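**Retrosynthetic overview**

1. Target ⇐ removal of a C8 silyl ether after double angeloylation (O3 and O10, two equivalents of angelic acid) of a tetraol in which only the allylic C8–OH is masked.
2. C8–O bond and C7=C14 methylene ⇐ ene reaction then [2,3]-sigmatropic shift of an allylseleninic acid on the 7(14)-ene; the C8 configuration is then fixed by oxidation and 1,3-anti hydride delivery from the bought C10 hydroxyl.
3. C8–C9 bond ⇐ radical allylation of (S)-1-iodo-3-methylbutane-2,3-diol (from methyl (R)-glycerate acetonide) by the ring allyl sulfone made from the isopropenyl group.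
4. Ring stereocentres ⇐ (R)-carvone: α′-hydroxylation, Mitsunobu inversion to the cis acetate, Luche reduction, hydroxyl-directed epoxidation.
5. Rings: the cyclohexane is bought with carvone; the oxirane is closed in step 4; no other ring is made.

Assumption: bisabolane numbering is used (ring C1 carries the chain, C2 OAc, C3 OAng, C4(Me)/C5 epoxide, C6 H2; chain C7(=C14H2)–C8(OH)–C9H2–C10(OAng)–C11(OH)Me2), and a two-stage operation whose intermediate is carried on crude counts as one step.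

**Route**

Step 1
Reactants: 1 (R)-(−)-carvone
Product: 3 (5S,6S)-6-hydroxy-2-methyl-5-(prop-1-en-2-yl)cyclohex-2-en-1-one, via potassium dienolate 2 (not isolated)
Conditions: KN(SiMe3)2, THF, −78 °C; (±)-2-(phenylsulfonyl)-3-phenyloxaziridine, −78 °C; AcOH quench
Reagents that add atoms: (±)-2-(phenylsulfonyl)-3-phenyloxaziridine, O=S(=O)(N1OC1c1ccccc1)c1ccccc1
Why: Kinetic deprotonation at the α′-CH2 (the future ring C2) gives the cross-conjugated dienolate, and Davis oxaziridine hydroxylation occurs anti to the neighbouring C1 isopropenyl group, so the C2 carbinol is set trans to C1 by the carvone stereocentre (minor cis epimer removed by chromatography).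

Step 2
Reactants: 3 (5S,6S)-6-hydroxy-2-methyl-5-(prop-1-en-2-yl)cyclohex-2-en-1-one
Product: 4 (1R,6S)-3-methyl-2-oxo-6-(prop-1-en-2-yl)cyclohex-3-en-1-yl acetate
Conditions: PPh3, DIAD, AcOH, PhMe, 0 → 25 °C
Reagents that add atoms: acetic acid, CC(=O)O
Why: Mitsunobu esterification, in which acetate displaces the oxyphosphonium-activated α-ketol in an SN2 step, inverts C2 and places the acetate cis to the C1 substituent.

Step 3
Reactants: 4 (1R,6S)-3-methyl-2-oxo-6-(prop-1-en-2-yl)cyclohex-3-en-1-yl acetate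
Product: 5 (1R,2S,6S)-2-hydroxy-3-methyl-6-(prop-1-en-2-yl)cyclohex-3-en-1-yl acetate
Conditions: NaBH4, CeCl3·7H2O, MeOH, −78 °C
Reagents that add atoms: none
Why: Luche 1,2-reduction; hydride attacks axially and anti to the pseudoaxial C2–OAc (Felkin–Anh, isopropenyl equatorial), the same facial course that turns carvone into cis-carveol, so the C3 hydroxyl ends cis to O2 and to the C1 substituent.

Step 4
Reactants: 5 (1R,2S,6S)-2-hydroxy-3-methyl-6-(prop-1-en-2-yl)cyclohex-3-en-1-yl acetate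
Product: 6 (1R,2R,3R,4S,6S)-2-hydroxy-1-methyl-4-(prop-1-en-2-yl)-7-oxabicyclo[4.1.0]heptan-3-yl acetate
Conditions: VO(acac)2 (cat.), t-BuOOH, CH2Cl2, 0 → 25 °C
Reagents that add atoms: tert-butyl hydroperoxide, CC(C)(C)OO
Why: Hydroxyl-directed vanadium-catalysed epoxidation (Sharpless–Michaelson) delivers oxygen to the allylic-alcohol alkene from the face of the C3–OH, fixing C4 and C5, and leaves the non-allylic isopropenyl alkene untouched.

Step 5
Reactants: 6 (1R,2R,3R,4S,6S)-2-hydroxy-1-methyl-4-(prop-1-en-2-yl)-7-oxabicyclo[4.1.0]heptan-3-yl acetate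
Product: 8 (1R,2R,3R,4S,6S)-2-hydroxy-1-methyl-4-[3-(phenylsulfonyl)prop-1-en-2-yl]-7-oxabicyclo[4.1.0]heptan-3-yl acetate, via allylic chloride 7 (not isolated)
Conditions: NaOCl (aq.), CeCl3·7H2O, CH2Cl2/H2O, 0 °C; crude chloride, PhSO2Na, Bu4NI (cat.), DMF, 25 °C
Reagents that add atoms: sodium benzenesulfinate, [Na+].[O-]S(=O)c1ccccc1
Why: Hypochlorous acid chlorinates the only alkene, the 1,1-disubstituted isopropenyl group, in an ene-type allylic chlorination, and the primary allylic chloride is then displaced by sulfinate sulfur (SN2); no stereocentre is touched.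

Step 6
Reactants: 9 methyl (R)-2,2-dimethyl-1,3-dioxolane-4-carboxylate
Product: 11 (R)-3-methylbutane-1,2,3-triol, via acetonide carbinol 10 (not isolated)
Conditions: MeMgBr (2.5 equiv), THF, 0 °C; then 2 M HCl (aq.), 25 °C
Reagents that add atoms: methylmagnesium bromide, C[Mg]Br
Why: Double Grignard addition to the ester followed by acid hydrolysis of the acetonide; the stereocentre (future C10) is bought with 9 and is not involved.

Step 7
Reactants: 11 (R)-3-methylbutane-1,2,3-triol
Product: 12 (S)-1-iodo-3-methylbutane-2,3-diol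
Conditions: I2, PPh3, imidazole, THF, 0 °C
Reagents that add atoms: iodine, II
Why: Garegg–Samuelsson (Appel-type) iodination is selective for the primary hydroxyl over the secondary and tertiary ones and leaves the stereocentre untouched (the descriptor changes only through priorities).

Step 8
Reactants: 8 (1R,2R,3R,4S,6S)-2-hydroxy-1-methyl-4-[3-(phenylsulfonyl)prop-1-en-2-yl]-7-oxabicyclo[4.1.0]heptan-3-yl acetate; 12 (S)-1-iodo-3-methylbutane-2,3-diol
Product: 13 (1R,2R,3R,4S,6S)-4-[(5R)-5,6-dihydroxy-6-methylhept-1-en-2-yl]-2-hydroxy-1-methyl-7-oxabicyclo[4.1.0]heptan-3-yl acetate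
Conditions: (Bu3Sn)2, hν (sunlamp), PhH, 30 °C, 12 in excess
Reagents that add atoms: none
Why: Keck-type radical allylation: Bu3Sn• abstracts iodine from 12, the primary radical adds to the CH2= terminus of the allyl sulfone, and β-scission of PhSO2• (trapped by the ditin) re-forms the 1,1-disubstituted alkene, forging C8–C9 under neutral conditions that tolerate the free hydroxyls, the acetate and the epoxide; no stereocentre is formed.

Step 9
Reactants: 13 (1R,2R,3R,4S,6S)-4-[(5R)-5,6-dihydroxy-6-methylhept-1-en-2-yl]-2-hydroxy-1-methyl-7-oxabicyclo[4.1.0]heptan-3-yl acetate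
Product: 16 (1R,2R,3R,4S,6S)-4-[(5R)-5,6-dihydroxy-6-methyl-3-oxohept-1-en-2-yl]-2-hydroxy-1-methyl-7-oxabicyclo[4.1.0]heptan-3-yl acetate, via allylseleninic acid 14 (not isolated), via allylic alcohol epimers 15 (not isolated)
Conditions: SeO2 (cat.), t-BuOOH, CH2Cl2, 25 °C; then MnO2, CH2Cl2, 25 °C
Reagents that add atoms: selenium dioxide, O=[Se]=O (catalytic oxygen carrier); tert-butyl hydroperoxide, CC(C)(C)OO (stoichiometric oxygen source)
Why: Riley allylic oxidation: the ene reaction of SeO2 at C14 gives the allylseleninic acid, whose [2,3]-sigmatropic rearrangement forms the C8–O bond and restores the C7=C14 methylene (allylic CH2 reacts in preference to the ring CH), and MnO2 then oxidises only the allylic carbinol, so the uncontrolled C8 configuration is erased in the enone.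

Step 10
Reactants: 16 (1R,2R,3R,4S,6S)-4-[(5R)-5,6-dihydroxy-6-methyl-3-oxohept-1-en-2-yl]-2-hydroxy-1-methyl-7-oxabicyclo[4.1.0]heptan-3-yl acetate
Product: 17 (1R,2R,3R,4S,6S)-2-hydroxy-1-methyl-4-[(3R,5R)-3,5,6-trihydroxy-6-methylhept-1-en-2-yl]-7-oxabicyclo[4.1.0]heptan-3-yl acetate
Conditions: Me4NBH(OAc)3, MeCN/AcOH, −30 °C
Reagents that add atoms: none
Why: Evans–Saksena reduction: the C10 hydroxyl binds the triacetoxyborohydride and delivers hydride intramolecularly through a chair transition state, giving the 1,3-anti diol and thus the (8R) carbinol under control of the bought C10 centre.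

Step 11
Reactants: 17 (1R,2R,3R,4S,6S)-2-hydroxy-1-methyl-4-[(3R,5R)-3,5,6-trihydroxy-6-methylhept-1-en-2-yl]-7-oxabicyclo[4.1.0]heptan-3-yl acetate
Product: 18 (1R,2R,3R,4S,6S)-4-[(3R,5R)-5,6-dihydroxy-6-methyl-3-(triethylsilyloxy)hept-1-en-2-yl]-2-hydroxy-1-methyl-7-oxabicyclo[4.1.0]heptan-3-yl acetate
Conditions: Et3SiCl (1.1 equiv), imidazole, CH2Cl2, −40 °C
Reagents that add atoms: chlorotriethylsilane, CC[Si](Cl)(CC)CC
Why: Kinetically controlled silylation picks the least hindered secondary (allylic) C8 hydroxyl; the C10–OH beside the quaternary carbinol, the ring C3–OH flanked by the epoxide carbon and the acetate, and the tertiary C11–OH react far more slowly.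

Step 12
Reactants: 18 (1R,2R,3R,4S,6S)-4-[(3R,5R)-5,6-dihydroxy-6-methyl-3-(triethylsilyloxy)hept-1-en-2-yl]-2-hydroxy-1-methyl-7-oxabicyclo[4.1.0]heptan-3-yl acetate; 19 angelic acid
Product: 21 (1S,2R,3R,4S,6S)-3-acetoxy-4-[(3R,5R)-6-hydroxy-6-methyl-5-{[(Z)-2-methylbut-2-enoyl]oxy}-3-(triethylsilyloxy)hept-1-en-2-yl]-1-methyl-7-oxabicyclo[4.1.0]heptan-2-yl (Z)-2-methylbut-2-enoate, via mixed anhydride 20 (not isolated)
Conditions: 19 (6 equiv), 2,4,6-Cl3C6H2COCl (6 equiv), Et3N, PhMe, 25 °C; then 18, 80 °C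
Reagents that add atoms: angelic acid, C/C=C(/C)C(=O)O (second equivalent of 19)
Why: Yamaguchi-type esterification through the mixed anhydride formed in the flask, run without DMAP so that the Z (angelate) geometry is kept; two equivalents of the anhydride are consumed, one at each remaining secondary hydroxyl (O3 and O10), while the tertiary alcohol and the silyl ether are inert and no stereocentre changes.

Step 13
Reactants: 21 bis-angelate triethylsilyl ether
Product: 22 target CNP0105552.1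
Conditions: HF·pyridine, pyridine, THF, 0 °C
Reagents that add atoms: none
Why: Buffered fluoride desilylation frees the C8 hydroxyl without touching the three esters or the epoxide.

**Compound list**

1 | (R)-(−)-carvone, (5R)-2-methyl-5-(prop-1-en-2-yl)cyclohex-2-en-1-one | C=C(C)[C@@H]1CC=C(C)C(=O)C1 | starting material
2 | potassium cross-conjugated dienolate of 1 (potassium 6-methyl-3-(prop-1-en-2-yl)cyclohexa-1,5-dien-1-olate, stereocentre as in 1) | C=C(C)[C@@H]1CC=C(C)C(O[K])=C1 | intermediate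
3 | (5S,6S)-6-hydroxy-2-methyl-5-(prop-1-en-2-yl)cyclohex-2-en-1-one (OH trans to isopropenyl) | C=C(C)[C@@H]1CC=C(C)C(=O)[C@H]1O | intermediate
4 | (1R,6S)-3-methyl-2-oxo-6-(prop-1-en-2-yl)cyclohex-3-en-1-yl acetate (OAc cis to isopropenyl) | C=C(C)[C@@H]1CC=C(C)C(=O)[C@@H]1OC(C)=O | intermediate
5 | (1R,2S,6S)-2-hydroxy-3-methyl-6-(prop-1-en-2-yl)cyclohex-3-en-1-yl acetate (OH, OAc, isopropenyl all cis) | C=C(C)[C@@H]1CC=C(C)[C@H](O)[C@@H]1OC(C)=O | intermediate
6 | (1R,2R,3R,4S,6S)-2-hydroxy-1-methyl-4-(prop-1-en-2-yl)-7-oxabicyclo[4.1.0]heptan-3-yl acetate (oxirane O, OH, OAc, isopropenyl on one face) | C=C(C)[C@@H]1C[C@@H]2O[C@]2(C)[C@H](O)[C@@H]1OC(C)=O | intermediate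
7 | (1R,2R,3R,4S,6S)-4-(3-chloroprop-1-en-2-yl)-2-hydroxy-1-methyl-7-oxabicyclo[4.1.0]heptan-3-yl acetate | C=C(CCl)[C@@H]1C[C@@H]2O[C@]2(C)[C@H](O)[C@@H]1OC(C)=O | intermediate
8 | (1R,2R,3R,4S,6S)-2-hydroxy-1-methyl-4-[3-(phenylsulfonyl)prop-1-en-2-yl]-7-oxabicyclo[4.1.0]heptan-3-yl acetate | C=C(CS(=O)(=O)c1ccccc1)[C@@H]1C[C@@H]2O[C@]2(C)[C@H](O)[C@@H]1OC(C)=O | intermediate
9 | methyl (R)-2,2-dimethyl-1,3-dioxolane-4-carboxylate | COC(=O)[C@H]1COC(C)(C)O1 | starting material
10 | (R)-2-(2,2-dimethyl-1,3-dioxolan-4-yl)propan-2-ol | CC(C)(O)[C@H]1COC(C)(C)O1 | intermediate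
11 | (R)-3-methylbutane-1,2,3-triol | OC[C@@H](O)C(C)(C)O | intermediate
12 | (S)-1-iodo-3-methylbutane-2,3-diol | IC[C@@H](O)C(C)(C)O | intermediate
13 | (1R,2R,3R,4S,6S)-4-[(5R)-5,6-dihydroxy-6-methylhept-1-en-2-yl]-2-hydroxy-1-methyl-7-oxabicyclo[4.1.0]heptan-3-yl acetate | C=C(CC[C@@H](O)C(C)(C)O)[C@@H]1C[C@@H]2O[C@]2(C)[C@H](O)[C@@H]1OC(C)=O | intermediate
14 | allylseleninic acid ene adduct: (5R)-5,6-dihydroxy-6-methyl-2-(ring of 13)hept-2-ene-1-seleninic acid, E/Z mixture | O[Se](=O)CC(=CC[C@@H](O)C(C)(C)O)[C@@H]1C[C@@H]2O[C@]2(C)[C@H](O)[C@@H]1OC(C)=O | intermediate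
15 | (1R,2R,3R,4S,6S)-2-hydroxy-1-methyl-4-[(5R)-3,5,6-trihydroxy-6-methylhept-1-en-2-yl]-7-oxabicyclo[4.1.0]heptan-3-yl acetate, both C8 epimers | C=C(C(O)C[C@@H](O)C(C)(C)O)[C@@H]1C[C@@H]2O[C@]2(C)[C@H](O)[C@@H]1OC(C)=O | intermediate
16 | (1R,2R,3R,4S,6S)-4-[(5R)-5,6-dihydroxy-6-methyl-3-oxohept-1-en-2-yl]-2-hydroxy-1-methyl-7-oxabicyclo[4.1.0]heptan-3-yl acetate | C=C(C(=O)C[C@@H](O)C(C)(C)O)[C@@H]1C[C@@H]2O[C@]2(C)[C@H](O)[C@@H]1OC(C)=O | intermediate
17 | (1R,2R,3R,4S,6S)-2-hydroxy-1-methyl-4-[(3R,5R)-3,5,6-trihydroxy-6-methylhept-1-en-2-yl]-7-oxabicyclo[4.1.0]heptan-3-yl acetate (8,10-anti) | C=C([C@H](O)C[C@@H](O)C(C)(C)O)[C@@H]1C[C@@H]2O[C@]2(C)[C@H](O)[C@@H]1OC(C)=O | intermediate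
18 | (1R,2R,3R,4S,6S)-4-[(3R,5R)-5,6-dihydroxy-6-methyl-3-(triethylsilyloxy)hept-1-en-2-yl]-2-hydroxy-1-methyl-7-oxabicyclo[4.1.0]heptan-3-yl acetate | C=C([C@H](O[Si](CC)(CC)CC)C[C@@H](O)C(C)(C)O)[C@@H]1C[C@@H]2O[C@]2(C)[C@H](O)[C@@H]1OC(C)=O | intermediate
19 | angelic acid, (Z)-2-methylbut-2-enoic acid | C/C=C(/C)C(=O)O | starting material
20 | (Z)-2-methylbut-2-enoic 2,4,6-trichlorobenzoic anhydride | C/C=C(/C)C(=O)OC(=O)c1c(Cl)cc(Cl)cc1Cl | intermediate
21 | (1S,2R,3R,4S,6S)-3-acetoxy-4-[(3R,5R)-6-hydroxy-6-methyl-5-{[(Z)-2-methylbut-2-enoyl]oxy}-3-(triethylsilyloxy)hept-1-en-2-yl]-1-methyl-7-oxabicyclo[4.1.0]heptan-2-yl (Z)-2-methylbut-2-enoate | C=C([C@H](O[Si](CC)(CC)CC)C[C@@H](OC(=O)/C(C)=C\C)C(C)(C)O)[C@@H]1C[C@@H]2O[C@]2(C)[C@H](OC(=O)/C(C)=C\C)[C@@H]1OC(C)=O | intermediate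
22 | CNP0105552.1, (1S,2R,3R,4S,6S)-3-acetoxy-4-[(3R,5R)-3,6-dihydroxy-6-methyl-5-{[(Z)-2-methylbut-2-enoyl]oxy}hept-1-en-2-yl]-1-methyl-7-oxabicyclo[4.1.0]heptan-2-yl (Z)-2-methylbut-2-enoate | C=C([C@H](O)C[C@@H](OC(=O)/C(C)=C\C)C(C)(C)O)[C@@H]1C[C@@H]2O[C@]2(C)[C@H](OC(=O)/C(C)=C\C)[C@@H]1OC(C)=O | target

**Step count and risks**

Total step count: 13. Longest linear sequence: 11 steps (1 → 22 through steps 1–5 and 8–13); the side-chain piece takes 2 steps (6 and 7) before the union.

The three steps most likely to fail: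

Step 2 (Mitsunobu inversion of the α-ketol). The activated carbinol lies next to an enolisable ketone and can eliminate toward the dienone and then the phenol instead of being displaced. The fallback sets out from 3 and comes back at 4: 3 is converted with Tf2O and pyridine in CH2Cl2 at −40 °C into the trans α-keto triflate (1S,6S)-3-methyl-2-oxo-6-(prop-1-en-2-yl)cyclohex-3-en-1-yl trifluoromethanesulfonate F1, and CsOAc with 18-crown-6 in toluene at 25 °C displaces the triflate with inversion to give 4.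

Step 8 (radical allylation). The chain may stall with a hindered, highly functionalised 2-substituted allyl sulfone, and the iodohydrin may be reduced or close to the epoxide. The fallback sets out from 7 (isolated after the first stage of step 5 instead of being carried on) and from 12, and comes back at 13: a nickel-catalysed reductive cross-electrophile coupling of the allylic chloride with the alkyl iodide (NiCl2(dme), 4,4′-di-tert-butyl-2,2′-bipyridine, Zn, DMA, 25 °C) joins C8 to C9 directly; this fallback makes no new compound (F0).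

Step 12 (double angeloylation). Both hydroxyls are hindered, the angelate can isomerise to the tiglate, and at 80 °C with Et3N the C2 acetate can migrate to the free O3 before acylation. The fallback sets out from 18 and comes back at 21: both hydroxyls are esterified under mild conditions (DCC, DMAP, CH2Cl2, 0 °C) with 2-[bis(2,2,2-trifluoroethoxy)phosphoryl]propanoic acid to give the bis(phosphonopropanoate) of 18 F2, and a double Still–Gennari olefination (KN(SiMe3)2, 18-crown-6, MeCHO, THF, −78 °C) then builds both (Z)-2-methylbut-2-enoates to give 21.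

Further compounds

F1 | step 2 | (1S,6S)-3-methyl-2-oxo-6-(prop-1-en-2-yl)cyclohex-3-en-1-yl trifluoromethanesulfonate | C=C(C)[C@@H]1CC=C(C)C(=O)[C@H]1OS(=O)(=O)C(F)(F)F
F0 | step 8 | none | none
F2 | step 12 | 18 esterified at O3 and O10 with 2-[bis(2,2,2-trifluoroethoxy)phosphoryl]propanoic acid (epimeric at the phosphorus-bearing carbons) | C=C([C@H](O[Si](CC)(CC)CC)C[C@@H](OC(=O)C(C)P(=O)(OCC(F)(F)F)OCC(F)(F)F)C(C)(C)O)[C@@H]1C[C@@H]2O[C@]2(C)[C@H](OC(=O)C(C)P(=O)(OCC(F)(F)F)OCC(F)(F)F)[C@@H]1OC(C)=O
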